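**Retrosynthetic overview**
1. No ring is built. The quinone ring comes from hydroquinone 1, dearomatised (through disodium salt 2) to the symmetric 2,5-dihydroxy-1,4-benzoquinone 3; the cyclohexene ring with its (S) centre comes from (S)-α-ionone 4.
2. Side chain from 4: conjugate reduction of the enone (silyl enol ether 5, then ketone 6), C2'=C3' disconnection by Horner–Wadsworth–Emmons olefination (E-ester 7), then ester to E-allylic alcohol 8.
3. Key disconnection: the quinone C3–C1' bond, made by direct palladium-catalysed dehydrative C–H allylation of 3 with 8; mono-allylation breaks the symmetry of 3 and gives 9.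
4. Last disconnection: the C5–OCH3 bond, by regioselective vinylogous esterification of 9 to the target 10.

Assumption: (S)-(−)-α-ionone 4 (≥98% ee) is bought enantiopure from a specialty supplier; its ring stereocentre is the only stereocentre of the target and is carried through unchanged.

**Step 1**
Reactants: 1 hydroquinone (benzene-1,4-diol)
Product: 3 2,5-dihydroxy-1,4-benzoquinone, via disodium dihydroxyquinone salt 2 (not isolated)
Conditions: 30% H2O2 (3.5 equiv), 50% aq. NaOH, 45 °C; then conc. HCl, 0 °C
Reagents that add atoms: hydrogen peroxide, OO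
Why: Oxidative dearomatisation: in strong alkali the hydroquinone dianion is oxidised by H2O2 and hydroxylated twice by hydroperoxide conjugate addition and re-oxidation (both new oxygens come from the peroxide), stopping at the symmetric dianion 2, which precipitates and is acidified; no stereocentre is involved.

**Step 2**
Reactants: 4 (S)-α-ionone [(3E)-4-[(1S)-2,6,6-trimethylcyclohex-2-en-1-yl]but-3-en-2-one]
Product: 6 (S)-dihydro-α-ionone [4-[(1S)-2,6,6-trimethylcyclohex-2-en-1-yl]butan-2-one], via silyl enol ether 5 (not isolated)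
Conditions: [CuH(PPh3)]6 (2 mol%), PhMe2SiH (1.5 equiv), toluene, rt; then 1 M HCl, THF, 0 °C
Reagents that add atoms: none
Why: Copper hydride-catalysed 1,4-reduction (conjugate hydrosilylation): the soft Cu–H adds only to the enone C=C, the copper enolate is silylated to 5 and hydrolysed to the ketone, the isolated trisubstituted ring alkene is inert, and without base the C1' centre (S, from 4) is neither epimerised nor isomerised towards the β-ionone skeleton.

**Step 3**
Reactants: 6 (S)-dihydro-α-ionone
Product: 7 ethyl (2E)-3-methyl-5-[(1S)-2,6,6-trimethylcyclohex-2-en-1-yl]pent-2-enoate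
Conditions: (EtO)2P(O)CH2CO2Et (1.6 equiv), NaH (1.5 equiv), THF, 0 °C → reflux; SiO2 chromatography (E:Z about 5:1, E isomer kept)
Reagents that add atoms: triethyl phosphonoacetate, CCOC(=O)CP(=O)(OCC)OCC
Why: Horner–Wadsworth–Emmons olefination: the stabilised phosphonate anion adds reversibly to the methyl ketone and the thermodynamically favoured E enoate (ester trans to the long chain) predominates and is separated from the minor Z ester; the C1' centre is remote and not acidic.

**Step 4**
Reactants: 7 ethyl (2E)-3-methyl-5-[(1S)-2,6,6-trimethylcyclohex-2-en-1-yl]pent-2-enoate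
Product: 8 (2E)-3-methyl-5-[(1S)-2,6,6-trimethylcyclohex-2-en-1-yl]pent-2-en-1-ol
Conditions: i-Bu2AlH (2.5 equiv), CH2Cl2, −78 → 0 °C; aq. KNaC4H4O6
Reagents that add atoms: none
Why: 1,2-Reduction of an α,β-unsaturated ester with an electrophilic aluminium hydride gives the allylic alcohol without touching either C=C, so the E geometry and the (S) centre are carried over unchanged.

**Step 5**
Reactants: 3 2,5-dihydroxy-1,4-benzoquinone (3 equiv); 8 (2E)-3-methyl-5-[(1S)-2,6,6-trimethylcyclohex-2-en-1-yl]pent-2-en-1-ol
Product: 9 2,5-dihydroxy-3-{(2E)-3-methyl-5-[(1S)-2,6,6-trimethylcyclohex-2-en-1-yl]pent-2-en-1-yl}cyclohexa-2,5-diene-1,4-dione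
Conditions: Pd(PPh3)4 (5 mol%), degassed 1,4-dioxane, 60 °C; excess 3 filtered off and recycled
Reagents that add atoms: none
Why: Proposed new method: 3 (pKa about 2.7) protonates the hydroxyl of 8 on zerovalent palladium so that water leaves and a π-allylpalladium cation forms, which the ambident dihydroxyquinone monoanion attacks through C3 at the unsubstituted allyl terminus (O-allylation gives a vinylogous allyl ester that re-ionises, so the C-allyl product is the thermodynamic sink), the E geometry surviving because syn/anti exchange needs a tertiary σ-allylpalladium and the three-fold excess of symmetric 3 holding back a second allylation; the closest known reaction type is the dehydrative Tsuji–Trost C-allylation of 2-hydroxy-1,4-naphthoquinone, 4-hydroxycoumarins and cyclic 1,3-diketones with allylic alcohols; this is the symmetry-breaking key step, no stereocentre is formed and the (S) centre is untouched.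

**Step 6**
Reactants: 9 2,5-dihydroxy-3-{(2E)-3-methyl-5-[(1S)-2,6,6-trimethylcyclohex-2-en-1-yl]pent-2-en-1-yl}cyclohexa-2,5-diene-1,4-dione
Product: 10 2-hydroxy-5-methoxy-3-{(2E)-3-methyl-5-[(1S)-2,6,6-trimethylcyclohex-2-en-1-yl]pent-2-en-1-yl}cyclohexa-2,5-diene-1,4-dione (target)
Conditions: MeOH, camphor-10-sulfonic acid (10 mol%), 40 °C, stopped when 9 is consumed
Reagents that add atoms: methanol, CO
Why: Acid-catalysed vinylogous Fischer esterification (addition–elimination): methanol displaces the hydroxyl of the hydroxy-enone unit next to C6–H, which is far less hindered than the unit flanked by the C3 side chain (either oxygen of the unhindered unit gives the same product after tautomerisation), while 10 mol% sulfonic acid at 40 °C does not protonate the trisubstituted alkenes, so geometry and the (S) centre are kept.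

**Compound list**
1 | hydroquinone (benzene-1,4-diol) | Oc1ccc(O)cc1 | starting material
2 | disodium salt of 2,5-dihydroxy-1,4-benzoquinone | [Na+].[Na+].[O-]C1=CC(=O)C([O-])=CC1=O | intermediate
3 | 2,5-dihydroxy-1,4-benzoquinone | OC1=CC(=O)C(O)=CC1=O | intermediate
4 | (S)-α-ionone, (3E)-4-[(1S)-2,6,6-trimethylcyclohex-2-en-1-yl]but-3-en-2-one | CC(=O)/C=C/[C@@H]1C(C)=CCCC1(C)C | starting material
5 | dimethyl(phenyl)({4-[(1S)-2,6,6-trimethylcyclohex-2-en-1-yl]but-2-en-2-yl}oxy)silane (E/Z mixture at the enol ether) | CC(O[Si](C)(C)c1ccccc1)=CC[C@@H]2C(C)=CCCC2(C)C | intermediate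
6 | (S)-dihydro-α-ionone, 4-[(1S)-2,6,6-trimethylcyclohex-2-en-1-yl]butan-2-one | CC(=O)CC[C@@H]1C(C)=CCCC1(C)C | intermediate
7 | ethyl (2E)-3-methyl-5-[(1S)-2,6,6-trimethylcyclohex-2-en-1-yl]pent-2-enoate | CCOC(=O)/C=C(\C)CC[C@@H]1C(C)=CCCC1(C)C | intermediate
8 | (2E)-3-methyl-5-[(1S)-2,6,6-trimethylcyclohex-2-en-1-yl]pent-2-en-1-ol | OC/C=C(\C)CC[C@@H]1C(C)=CCCC1(C)C | intermediate
9 | 2,5-dihydroxy-3-{(2E)-3-methyl-5-[(1S)-2,6,6-trimethylcyclohex-2-en-1-yl]pent-2-en-1-yl}cyclohexa-2,5-diene-1,4-dione | OC1=CC(=O)C(O)=C(C/C=C(\C)CC[C@@H]2C(C)=CCCC2(C)C)C1=O | intermediate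
10 | 2-hydroxy-5-methoxy-3-{(2E)-3-methyl-5-[(1S)-2,6,6-trimethylcyclohex-2-en-1-yl]pent-2-en-1-yl}cyclohexa-2,5-diene-1,4-dione | COC1=CC(=O)C(O)=C(C/C=C(\C)CC[C@@H]2C(C)=CCCC2(C)C)C1=O | target

**Totals**
Total step count: 6. Longest linear sequence: 5 steps (4 → 6 → 7 → 8 → 9 → 10; step 1 is a one-step branch to 3).

**Steps most likely to fail, with fallbacks**

Step 5 is the largest risk. Possible failures are double allylation, persistent O-allyl products, erosion of E geometry through reversible O-attack at the tertiary allyl terminus, or poisoning of the palladium catalyst by the quinone. The fallback gives up the quinone nucleophile for a protected arene; it sets out from 8 and comes back to the route at 10. PBr3 (0.4 equiv) in Et2O at 0 °C converts 8 into (2E)-1-bromo-3-methyl-5-[(1S)-2,6,6-trimethylcyclohex-2-en-1-yl]pent-2-ene F1. Purchased 1,2,4,5-tetramethoxybenzene is deprotonated with n-BuLi/TMEDA in THF at 0 °C to 2,3,5,6-tetramethoxyphenyllithium F2. This is alkylated by F1 (CuBr·SMe2 10 mol%, −78 °C → rt) to the allylated tetramethoxybenzene F3. (NH4)2Ce(NO3)6 in MeCN/H2O at 0 °C oxidises F3 to the 3-alkyl-2,5-dimethoxy-1,4-benzoquinone F4. Aqueous HClO4 in THF at rt then hydrolyses the twisted methoxy group next to the side chain and gives 10.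

Step 6 is the second risk. The second hydroxyl may also be methylated, or the acid may cyclise the allyl hydroxyquinone onto its C2'=C3' alkene. The fallback changes the order of events so that the terpene never meets acid and the regiochemistry is fixed by construction; it sets out from 3 and comes back at 10. Compound 3 is mono-methylated first (MeOH, camphor-10-sulfonic acid cat., rt, stopped early, unreacted 3 filtered off and recycled) to 2-hydroxy-5-methoxy-1,4-benzoquinone F5. Its single hydroxy-enone unit is then C-allylated with 8 under the step 5 conditions (Pd(PPh3)4, 1,4-dioxane, 60 °C) to give 10 directly.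

Step 3 is the third risk. The E:Z ratio of the olefination of a methyl ketone may be lower than hoped, and the isomers may separate poorly. The fallback builds the trisubstituted alkene by carbometalation instead; it sets out from 6 and comes back at 7. LiN(i-Pr)2 in THF at −78 °C followed by ClP(O)(OEt)2 gives the terminal enol phosphate F6. A second portion of LiN(i-Pr)2 (2.3 equiv, −78 °C → rt) eliminates it to the terminal alkyne F7. AlMe3 (2 equiv) with Cp2ZrCl2 (0.25 equiv) in ClCH2CH2Cl at rt adds methyl and aluminium syn across the triple bond to the (E)-alkenyldimethylalane F8, which is quenched with ClCO2Et to give 7 with ≥98% E.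

**Further compounds**
F1 | step 5 | (2E)-1-bromo-3-methyl-5-[(1S)-2,6,6-trimethylcyclohex-2-en-1-yl]pent-2-ene | BrC/C=C(\C)CC[C@@H]1C(C)=CCCC1(C)C
F2 | step 5 | 2,3,5,6-tetramethoxyphenyllithium | [Li]c1c(OC)c(OC)cc(OC)c1OC
F3 | step 5 | 1,2,4,5-tetramethoxy-3-{(2E)-3-methyl-5-[(1S)-2,6,6-trimethylcyclohex-2-en-1-yl]pent-2-en-1-yl}benzene | COc1cc(OC)c(OC)c(C/C=C(\C)CC[C@@H]2C(C)=CCCC2(C)C)c1OC
F4 | step 5 | 2,5-dimethoxy-3-{(2E)-3-methyl-5-[(1S)-2,6,6-trimethylcyclohex-2-en-1-yl]pent-2-en-1-yl}cyclohexa-2,5-diene-1,4-dione | COC1=CC(=O)C(OC)=C(C/C=C(\C)CC[C@@H]2C(C)=CCCC2(C)C)C1=O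
F5 | step 6 | 2-hydroxy-5-methoxy-1,4-benzoquinone | COC1=CC(=O)C(O)=CC1=O
F6 | step 3 | diethyl 4-[(1S)-2,6,6-trimethylcyclohex-2-en-1-yl]but-1-en-2-yl phosphate | C=C(CC[C@@H]1C(C)=CCCC1(C)C)OP(=O)(OCC)OCC
F7 | step 3 | 4-[(1S)-2,6,6-trimethylcyclohex-2-en-1-yl]but-1-yne | C#CCC[C@@H]1C(C)=CCCC1(C)C
F8 | step 3 | dimethyl{(1E)-2-methyl-4-[(1S)-2,6,6-trimethylcyclohex-2-en-1-yl]but-1-en-1-yl}alane | C[Al](C)/C=C(\C)CC[C@@H]1C(C)=CCCC1(C)C
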